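**Retrosynthetic overview**

- Feature: ring B is the methyl salicylate ring, labelled here C1 (carbon bearing CO2Me), C2 and C3 (methyl carbons), C4 (carbon bearing the depside oxygen), C5 (methyl carbon) and C6 (carbon bearing OH). Its segment C3–C4–C5–C6, with two methyls and two oxygens, is methyl 2-methyl-3-oxopentanoate acylated on the ketone oxygen, and C1–C2 with the C2 methyl is a buta-2,3-dienoate. The hindered ester C4–O–CO–ring A can therefore be made as an enol ester before ring B exists.
- Last disconnection: the two free phenols of ring A (the chlorinated ring) are unmasked from MOM ethers.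
- Key disconnection: ring B is opened at C2–C3 and C1–C6 into a 3-acyloxy-1-methoxy-1-silyloxy diene that carries ring A, and methyl buta-2,3-dienoate. In the forward sense, [4+2] cycloaddition, loss of methanol from C6 and shift of the exocyclic C2 methylene into the ring give the arene.
- The diene comes from γ-deprotonation and O-silylation of an enol ester. That enol ester is formed by O-acylation of the β-keto ester enolate with the ring A acid chloride, which is made from commercial methyl 2,4-dihydroxy-3,6-dimethylbenzoate (chlorination, MOM protection, saponification, chloroenamine).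
- Ring order: ring A is bought as an arene; ring B is the only ring that is built, and it is formed in the penultimate step.

Key step: step 7

Remark on the chemistry: the enol ester made in step 5 is drawn as its E isomer (acyloxy trans to CO2Me), the isomer expected from the open, non-chelated enolate. This double bond becomes a single bond in the diene, so a Z component would be taken through step 6 as well.

**Route**

Step 1
Reactants: 1 methyl 2,4-dihydroxy-3,6-dimethylbenzoate
Product: 2 methyl 5-chloro-2,4-dihydroxy-3,6-dimethylbenzoate
Conditions: SO2Cl2 (1.05 equiv), CH2Cl2/Et2O, 0 °C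
Reagents that add atoms: sulfuryl chloride, O=S(=O)(Cl)Cl
Why: Electrophilic aromatic chlorination goes to C5, the only unsubstituted ring carbon, which is ortho to the 4-hydroxyl and para to the 2-hydroxyl; one equivalent at 0 °C should avoid over-chlorination to a cyclohexadienone.

Step 2
Reactants: 2 methyl 5-chloro-2,4-dihydroxy-3,6-dimethylbenzoate
Product: 3 methyl 5-chloro-2,4-bis(methoxymethoxy)-3,6-dimethylbenzoate
Conditions: NaH (2.6 equiv), MOMCl (2.6 equiv), DMF, 0 → 20 °C
Reagents that add atoms: chloromethyl methyl ether, COCCl
Why: Williamson etherification of both phenoxides; NaH in DMF is strong enough to break the hydrogen bond of the 2-hydroxyl to the ester, and the methyl ester is untouched.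

Step 3
Reactants: 3 methyl 5-chloro-2,4-bis(methoxymethoxy)-3,6-dimethylbenzoate
Product: 4 5-chloro-2,4-bis(methoxymethoxy)-3,6-dimethylbenzoic acid
Conditions: KOH, DMSO/H2O (4:1), 80 °C; then aq. KHSO4 to pH 4, 0 °C
Reagents that add atoms: potassium hydroxide, [K+].[OH-]
Why: Saponification of a 2,6-disubstituted methyl benzoate by poorly solvated hydroxide in aqueous DMSO is the standard answer to such hindered esters; the MOM ethers and the aryl chloride are stable to base, and the acid is set free cold at pH 4 so that the acetals survive.

Step 4
Reactants: 4 5-chloro-2,4-bis(methoxymethoxy)-3,6-dimethylbenzoic acid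
Product: 5 5-chloro-2,4-bis(methoxymethoxy)-3,6-dimethylbenzoyl chloride
Conditions: 1-chloro-N,N,2-trimethylprop-1-en-1-amine (1.2 equiv), CH2Cl2, 0 → 20 °C; concentrated and used crude
Reagents that add atoms: 1-chloro-N,N,2-trimethylprop-1-en-1-amine, CC(C)=C(Cl)N(C)C
Why: The Ghosez chloroenamine converts carboxylic acids into acid chlorides under neutral conditions without setting HCl free, which protects the MOM acetals, in particular the ortho one that could otherwise close onto the acyl group.

Step 5
Reactants: 5 5-chloro-2,4-bis(methoxymethoxy)-3,6-dimethylbenzoyl chloride; 6 methyl 2-methyl-3-oxopentanoate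
Product: 8 methyl (2E)-3-{[5-chloro-2,4-bis(methoxymethoxy)-3,6-dimethylbenzoyl]oxy}-2-methylpent-2-enoate, via sodium enolate 7 (not isolated)
Conditions: 6 (1.3 equiv), NaH (1.3 equiv), THF/DMPU, 0 °C; then 5 in THF, 0 → 20 °C
Reagents that add atoms: none
Why: O-Acylation of a β-keto ester enolate: the α-methyl group disfavors C-acylation (a quaternary carbon would result), and the hard, hindered aroyl chloride and the loose ion pair in the dipolar cosolvent direct attack through oxygen to give the enol ester.

Step 6
Reactants: 8 methyl (2E)-3-{[5-chloro-2,4-bis(methoxymethoxy)-3,6-dimethylbenzoyl]oxy}-2-methylpent-2-enoate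
Product: 10 (3Z)-1-methoxy-2-methyl-1-[(trimethylsilyl)oxy]penta-1,3-dien-3-yl 5-chloro-2,4-bis(methoxymethoxy)-3,6-dimethylbenzoate (ketene acetal geometry unassigned), via lithium dienolate 9 (not isolated)
Conditions: Me3SiCl (3 equiv) present from the start, LiN(i-Pr)2 (1.05 equiv, commercial solution), THF, −78 °C → 0 °C; evaporation, pentane, filtration under argon; used crude
Reagents that add atoms: chlorotrimethylsilane, C[Si](C)(C)Cl
Why: Vinylogous (γ) deprotonation of a β-oxygenated enoate and O-silylation of the dienolate is the way Brassard- and Chan-type dienes are made; the internal quench traps the dienolate before acyl transfer, the twisted 2,6-disubstituted ring A ester is shielded from the amide, and the new C3=C4 bond should form Z (methyl cis to the acyloxy oxygen) to avoid allylic strain with the C5 methyl.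

Step 7
Reactants: 10 (3Z)-1-methoxy-2-methyl-1-[(trimethylsilyl)oxy]penta-1,3-dien-3-yl 5-chloro-2,4-bis(methoxymethoxy)-3,6-dimethylbenzoate; 11 methyl buta-2,3-dienoate
Product: 14 methyl 4-{[5-chloro-2,4-bis(methoxymethoxy)-3,6-dimethylbenzoyl]oxy}-2-hydroxy-3,5,6-trimethylbenzoate, via cycloadduct ketal 12 (not isolated), via aryl silyl ether 13 (not isolated)
Conditions: 11 (2 equiv), toluene, 90 °C, sealed tube; then aq. citric acid, THF, 20 °C
Reagents that add atoms: none
Why: Thermal [4+2] cycloaddition in which the ketene acetal oxygens and the C4 acyloxy group both raise the HOMO coefficient at the methyl-bearing terminus C3, which bonds to the electrophilic central carbon of the allenoate while C6 bonds to the ester-bearing carbon; adduct 12 then ionizes at the mixed ketal C6, loses methanol across C6–C1, and the resulting methylidene-cyclohexadiene moves a hydrogen from C3 to the exocyclic CH2 to give arene 13, whose labile aryl silyl ether is hydrolyzed in the mild acidic work-up. The closest known reaction type is the Diels–Alder reaction of 1-alkoxy-1-silyloxybuta-1,3-dienes (Brassard and Chan type) with allenic esters, followed by aromatization to 6-methylsalicylates. Ring B, a six-membered carbocycle, is closed by intermolecular cycloaddition in which both new bonds (C2–C3 and C1–C6) are formed in the same step, suprafacially on both partners. No stereocenter remains, since the three sp3 centers of 12 (C1, C3 and C6) are formed without control and are all erased on aromatization. The step needs regioselectivity and site selectivity: the matched donor pattern of the diene secures the first, the ester activates only the conjugated double bond of the allene, and only the 3Z diene (terminal methyl outward) can reach the s-cis conformation, so a 3E component would stay behind. The MOM ethers, the aryl chloride and the hindered ring A ester should be inert to the heating and to citric acid.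

Step 8
Reactants: 14 methyl 4-{[5-chloro-2,4-bis(methoxymethoxy)-3,6-dimethylbenzoyl]oxy}-2-hydroxy-3,5,6-trimethylbenzoate
Product: 15 methyl 4-[(5-chloro-2,4-dihydroxy-3,6-dimethylbenzoyl)oxy]-2-hydroxy-3,5,6-trimethylbenzoate
Conditions: HCl (1.25 M in MeOH), CH2Cl2/MeOH, 0 → 20 °C
Reagents that add atoms: none
Why: Acid-catalyzed transacetalization of the aryl MOM ethers to methanol; the depside ester is flanked by ortho substituents on both its acyl and its aryloxy side, and the methyl ester can only exchange with methanol degenerately, so both esters should survive.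

**Compound list**

1 | methyl 2,4-dihydroxy-3,6-dimethylbenzoate | COC(=O)c1c(C)cc(O)c(C)c1O | starting material
2 | methyl 5-chloro-2,4-dihydroxy-3,6-dimethylbenzoate | COC(=O)c1c(C)c(Cl)c(O)c(C)c1O | intermediate
3 | methyl 5-chloro-2,4-bis(methoxymethoxy)-3,6-dimethylbenzoate | COC(=O)c1c(C)c(Cl)c(OCOC)c(C)c1OCOC | intermediate
4 | 5-chloro-2,4-bis(methoxymethoxy)-3,6-dimethylbenzoic acid | OC(=O)c1c(C)c(Cl)c(OCOC)c(C)c1OCOC | intermediate
5 | 5-chloro-2,4-bis(methoxymethoxy)-3,6-dimethylbenzoyl chloride | ClC(=O)c1c(C)c(Cl)c(OCOC)c(C)c1OCOC | intermediate
6 | methyl 2-methyl-3-oxopentanoate (racemic) | CCC(=O)C(C)C(=O)OC | starting material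
7 | sodium 1-methoxy-2-methyl-1-oxopent-2-en-3-olate (sodium enolate of 6, not isolated) | CCC([O-])=C(C)C(=O)OC.[Na+] | intermediate
8 | methyl (2E)-3-{[5-chloro-2,4-bis(methoxymethoxy)-3,6-dimethylbenzoyl]oxy}-2-methylpent-2-enoate | CC/C(OC(=O)c1c(C)c(Cl)c(OCOC)c(C)c1OCOC)=C(/C)C(=O)OC | intermediate
9 | lithium (3Z)-3-{[5-chloro-2,4-bis(methoxymethoxy)-3,6-dimethylbenzoyl]oxy}-1-methoxy-2-methylpenta-1,3-dien-1-olate (lithium dienolate of 8, not isolated) | C/C=C(OC(=O)c1c(C)c(Cl)c(OCOC)c(C)c1OCOC)/C(C)=C(OC)[O-].[Li+] | intermediate
10 | (3Z)-1-methoxy-2-methyl-1-[(trimethylsilyl)oxy]penta-1,3-dien-3-yl 5-chloro-2,4-bis(methoxymethoxy)-3,6-dimethylbenzoate (ketene acetal geometry unassigned) | C/C=C(OC(=O)c1c(C)c(Cl)c(OCOC)c(C)c1OCOC)/C(C)=C(OC)O[Si](C)(C)C | intermediate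
11 | methyl buta-2,3-dienoate | COC(=O)C=C=C | starting material
12 | methyl 4-{[5-chloro-2,4-bis(methoxymethoxy)-3,6-dimethylbenzoyl]oxy}-6-methoxy-3,5-dimethyl-2-methylidene-6-[(trimethylsilyl)oxy]cyclohex-4-ene-1-carboxylate (mixture of diastereomers, not isolated) | COC(=O)C1C(=C)C(C)C(OC(=O)c2c(C)c(Cl)c(OCOC)c(C)c2OCOC)=C(C)C1(OC)O[Si](C)(C)C | intermediate
13 | methyl 4-{[5-chloro-2,4-bis(methoxymethoxy)-3,6-dimethylbenzoyl]oxy}-3,5,6-trimethyl-2-[(trimethylsilyl)oxy]benzoate (not isolated) | COC(=O)c1c(C)c(C)c(OC(=O)c2c(C)c(Cl)c(OCOC)c(C)c2OCOC)c(C)c1O[Si](C)(C)C | intermediate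
14 | methyl 4-{[5-chloro-2,4-bis(methoxymethoxy)-3,6-dimethylbenzoyl]oxy}-2-hydroxy-3,5,6-trimethylbenzoate | COC(=O)c1c(C)c(C)c(OC(=O)c2c(C)c(Cl)c(OCOC)c(C)c2OCOC)c(C)c1O | intermediate
15 | methyl 4-[(5-chloro-2,4-dihydroxy-3,6-dimethylbenzoyl)oxy]-2-hydroxy-3,5,6-trimethylbenzoate | COC(=O)c1c(C)c(C)c(OC(=O)c2c(C)c(Cl)c(O)c(C)c2O)c(C)c1O | target

**Step count and risks**

Total step count: 8. Longest linear sequence: 8 steps (1 → 2 → 3 → 4 → 5 → 8 → 10 → 14 → 15); compounds 6 and 11 are bought.

Steps most likely to fail:

1. Step 7 (cycloaddition and aromatization). The acyloxy group donates less than a silyloxy or alkoxy group and both diene termini are substituted, so ring formation may be slow. Desilylation of the ketene acetal by adventitious water or oligomerization of the allenoate may then win, and aromatization may stall before the exocyclic alkene has moved into the ring. The fallback gives up the cycloaddition; it sets out from compound 1 and comes back at compound 14. Rieche formylation of 1 (Cl2CHOMe, TiCl4, CH2Cl2) at its only free ring position should give methyl 5-formyl-2,4-dihydroxy-3,6-dimethylbenzoate F1. Hydrogenolysis of the ortho-hydroxy aldehyde (H2, Pd/C, AcOH) should give methyl 2,4-dihydroxy-3,5,6-trimethylbenzoate F2. Its non-chelated 4-hydroxyl is the more acidic one; as the monosodium phenoxide (NaH, 1 equiv, THF/DMF) it would be acylated by acid chloride 5 to give 14, which continues with step 8.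

2. Step 6 (diene formation). The amide base may instead deprotonate the benzylic methyl ortho to the ring A ester. The aroyloxy group may be lost by elimination to an allenoate, the acyl group may shift from oxygen to carbon in the dienolate before silylation, or the new double bond may form with the methyl inward. The fallback moves the strong-base step ahead of the attachment of ring A; it sets out from compound 6 and comes back at compound 14. Silylation of 6 (Et3N, Me3SiCl) should give methyl 2-methyl-3-[(trimethylsilyl)oxy]pent-2-enoate F3. Deprotonation and silylation (LiN(i-Pr)2, Me3SiCl, THF, −78 °C) should give (3Z)-1-methoxy-2-methyl-1,3-bis[(trimethylsilyl)oxy]penta-1,3-diene F4. Cycloaddition of this more electron-rich diene with 11 (toluene, heat) and acidic work-up should give the phenol methyl 2,4-dihydroxy-3,5,6-trimethylbenzoate F2, which is acylated at its 4-hydroxyl with 5 (NaH, THF/DMF) to give 14.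

3. Step 5 (O-acylation). The hindered acid chloride may react slowly, attack may occur through carbon, or the acid chloride may decompose through its ortho MOM group before it is consumed. The fallback changes both partners; it sets out from compounds 4 and 6 and comes back at compound 8. Acid 4 with cyanuric fluoride and pyridine (CH2Cl2) should give 5-chloro-2,4-bis(methoxymethoxy)-3,6-dimethylbenzoyl fluoride F5, which is stable to handling. Fluoride-catalyzed O-acylation (Bu4NF, catalytic, THF) of the silyl enol ether methyl 2-methyl-3-[(trimethylsilyl)oxy]pent-2-enoate F3, prepared from 6 as described under step 6, should then give enol ester 8 through the ammonium enolate, with the fluoride regenerated.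

**Further compounds**

F1 | step 7 | methyl 5-formyl-2,4-dihydroxy-3,6-dimethylbenzoate | COC(=O)c1c(C)c(C=O)c(O)c(C)c1O
F2 | step 7 | methyl 2,4-dihydroxy-3,5,6-trimethylbenzoate | COC(=O)c1c(C)c(C)c(O)c(C)c1O
F3 | step 6 | methyl 2-methyl-3-[(trimethylsilyl)oxy]pent-2-enoate (geometry unassigned) | CCC(O[Si](C)(C)C)=C(C)C(=O)OC
F4 | step 6 | (3Z)-1-methoxy-2-methyl-1,3-bis[(trimethylsilyl)oxy]penta-1,3-diene | C/C=C(O[Si](C)(C)C)/C(C)=C(OC)O[Si](C)(C)C
F5 | step 5 | 5-chloro-2,4-bis(methoxymethoxy)-3,6-dimethylbenzoyl fluoride | FC(=O)c1c(C)c(Cl)c(OCOC)c(C)c1OCOC
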